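**Plan**

- Cuts: after removal of the O-benzyl groups, only the two aryl–C2 bonds are cut, C2–C1' of the flavanone and C2''–C1''' of the flavone. The C3'–C3''' biaryl bond is never made: it is bought as 2,2'-biphenol, whose two carbons para to OH are exactly C1' and C1'''.
- Enabling feature: both C rings are the same 5,7-dioxygenated benzo-4-pyranone (O1–C2–C3–C4(=O)–C4a–C8a) at two oxidation levels, and each carries at C2 only an aryl carbon. One building block, 5,7-bis(benzyloxy)chromone, therefore serves twice and no pyranone ring is built on the biaryl.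
- Forward order: biphenol → dibenzyl ether → 5,5'-dibromide → mono Br/Li exchange → boronic acid. Pd(II)/O2 oxidative C2-arylation of the chromone keeps the pyranone flat (flavone half). Br → B(OH)2. A second chromone is then arylated at C2 by Rh-catalysed asymmetric 1,4-addition, which joins the halves and turns the flat pyranone into the C2-stereogenic dihydropyranone. Hydrogenolysis ends the route.
- Stereochemistry: the single stereocentre (2S) comes from the chiral Rh–bisphosphine catalyst in the last C–C bond formation. Only neutral hydrogenolysis follows, so the retro-oxa-Michael racemisation channel stays closed.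

Key step: step 8

Assumption: the sense of induction of the Rh/(S)-biaryl-bisphosphine catalyst on the chromone is taken to follow the model established for 2-cyclohexenone ((S)-ligand → (2S)-flavanone); it is fixed on chromone/phenylboronic acid before material is committed, and the (R)-ligand is used if the model reaction shows the opposite sense.

**Step 1**
Reactants: 1 biphenyl-2,2'-diol
Product: 2 2,2'-bis(benzyloxy)biphenyl
Conditions: BnBr (2.4 equiv), K2CO3, DMF, 60 °C
Reagents that add atoms: benzyl bromide, BrCc1ccccc1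
Why: Williamson ether synthesis masks both phenols as benzyl ethers, which tolerate organolithium, Pd(II)/O2 and Rh(I) chemistry and leave at the end under neutral hydrogenolysis.

**Step 2**
Reactants: 2 2,2'-bis(benzyloxy)biphenyl
Product: 3 2,2'-bis(benzyloxy)-5,5'-dibromobiphenyl
Conditions: NBS (2.1 equiv), MeCN, rt, dark
Reagents that add atoms: N-bromosuccinimide, O=C1CCC(=O)N1Br
Why: Electrophilic aromatic bromination of an aryl alkyl ether with NBS in MeCN goes para to the ether oxygen, which places the two handles on the carbons that become C1' and C1''' while the unactivated benzyl rings stay untouched.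

**Step 3**
Reactants: 3 2,2'-bis(benzyloxy)-5,5'-dibromobiphenyl
Product: 6 [4-(benzyloxy)-3-[2-(benzyloxy)-5-bromophenyl]phenyl]boronic acid, via monoaryllithium 4 (not isolated), via lithium triisopropoxyborate 5 (not isolated)
Conditions: n-BuLi (1.0 equiv, slow addition), THF, −78 °C; B(OiPr)3 (1.5 equiv), −78 °C to rt; 1 M HCl
Reagents that add atoms: triisopropyl borate, CC(C)OB(OC(C)C)OC(C)C; water, O
Why: Mono bromine–lithium exchange of a symmetrical dibromobiaryl with one equivalent of n-BuLi at low temperature is a known selective desymmetrisation, and borate trapping with acidic hydrolysis should give the boronic acid while the second C–Br bond is kept for step 7.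

**Step 4**
Reactants: 7 1-(2,4,6-trihydroxyphenyl)ethanone
Product: 8 1-[2,4-bis(benzyloxy)-6-hydroxyphenyl]ethanone
Conditions: BnBr (2.1 equiv), K2CO3, DMF, rt
Reagents that add atoms: benzyl bromide, BrCc1ccccc1
Why: Williamson etherification takes the para-OH and one ortho-OH, whereas the remaining ortho-OH, hydrogen-bonded to the acetyl carbonyl, is the least nucleophilic and stays free for the pyranone closure.

**Step 5**
Reactants: 8 1-[2,4-bis(benzyloxy)-6-hydroxyphenyl]ethanone
Product: 10 5,7-bis(benzyloxy)-4H-chromen-4-one, via enaminone 9 (not isolated)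
Conditions: DMF-DMA, toluene, 100 °C; then conc. HCl, CH2Cl2, rt
Reagents that add atoms: N,N-dimethylformamide dimethyl acetal, COC(OC)N(C)C
Why: Enaminone formation at the acetyl CH3 followed by acid-promoted 6-endo addition of the free phenol and loss of dimethylamine is the standard synthesis of 2,3-unsubstituted chromones.

**Step 6**
Reactants: 6 [4-(benzyloxy)-3-[2-(benzyloxy)-5-bromophenyl]phenyl]boronic acid; 10 5,7-bis(benzyloxy)-4H-chromen-4-one (1.5 equiv)
Product: 11 5,7-bis(benzyloxy)-2-[4-(benzyloxy)-3-[2-(benzyloxy)-5-bromophenyl]phenyl]-4H-chromen-4-one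
Conditions: Pd(TFA)2 (10 mol %), O2 (1 atm), DMSO, 80 °C
Reagents that add atoms: none
Why: In this Pd(II)-catalysed aerobic oxidative boron-Heck arylation, transmetalation, carbopalladation that puts the aryl group on C2 (β to the carbonyl) and β-hydride elimination from the palladium enolate (any flavanone formed by protonation being dehydrogenated by the same Pd(II)/DMSO/O2 system) should restore the flat pyranone, and the C–Br bond should survive because no phosphine-ligated Pd(0) is present.

**Step 7**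
Reactants: 11 5,7-bis(benzyloxy)-2-[4-(benzyloxy)-3-[2-(benzyloxy)-5-bromophenyl]phenyl]-4H-chromen-4-one
Product: 12 [4-(benzyloxy)-3-[2-(benzyloxy)-5-[5,7-bis(benzyloxy)-4-oxo-4H-chromen-2-yl]phenyl]phenyl]boronic acid
Conditions: B2(OH)4 (3 equiv), XPhos Pd G2 (2 mol %), XPhos (4 mol %), KOAc (3 equiv), EtOH/THF, 80 °C; aqueous work-up
Reagents that add atoms: tetrahydroxydiboron, OB(O)B(O)O
Why: Miyaura-type Pd(0)-catalysed borylation of the aryl bromide with tetrahydroxydiboron should give the free boronic acid directly, so that the key step can be run without the strong base that a boronic ester would need.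

**Step 8**
Reactants: 12 [4-(benzyloxy)-3-[2-(benzyloxy)-5-[5,7-bis(benzyloxy)-4-oxo-4H-chromen-2-yl]phenyl]phenyl]boronic acid; 10 5,7-bis(benzyloxy)-4H-chromen-4-one (2 equiv, excess recovered)
Product: 13 (2S)-5,7-bis(benzyloxy)-2-[4-(benzyloxy)-3-[2-(benzyloxy)-5-[5,7-bis(benzyloxy)-4-oxo-4H-chromen-2-yl]phenyl]phenyl]-2,3-dihydro-4H-chromen-4-one
Conditions: [RhCl(C2H4)2]2 (2.5 mol %), (S)-MeO-F12-BIPHEP [(S)-2,2'-bis[bis(3,4,5-trifluorophenyl)phosphino]-6,6'-dimethoxybiphenyl] (5.5 mol %), aq KOH (10 mol %), toluene/H2O 10:1, 40 °C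
Reagents that add atoms: none
Why: Hayashi–Miyaura reaction: the Rh(I)–OH complex of the electron-poor bisphosphine transmetalates with 12, the aryl–Rh species binds the C2=C3 bond of 10 and inserts so that the aryl carbon C1' bonds to C2, and the oxa-π-allyl rhodium enolate is hydrolysed by water to the ketone with return of Rh–OH. The closest known reaction type is the Rh/electron-poor biaryl bisphosphine 1,4-addition of arylboronic acids to chromones, 5,7-dioxygenated ones included, which gives flavanones. No ring is closed; the ring that changes is the flat 4-pyranone ring of 10, which becomes the dihydropyranone ring of the flavanone as C2 turns sp3. The new stereocentre C2 is controlled by the C2-symmetric ligand, which exposes one enantioface of the chromone in the carbometalation, the (S)-ligand being expected to give (2S) by the model for 2-cyclohexenone. The step needs chemoselectivity for the C2-unsubstituted chromone 10 over the flavone unit already present in 12 and 13, which the aryl group at C2'' secures because a β,β-disubstituted enone does not insert under these conditions, and it needs the product to survive, which the nearly base-free medium at 40 °C secures against ring opening to the chalcone.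

**Step 9**
Reactants: 13 (2S)-5,7-bis(benzyloxy)-2-[4-(benzyloxy)-3-[2-(benzyloxy)-5-[5,7-bis(benzyloxy)-4-oxo-4H-chromen-2-yl]phenyl]phenyl]-2,3-dihydro-4H-chromen-4-one
Product: 14 2-[3-[5-[(2S)-5,7-dihydroxy-4-oxo-3,4-dihydro-2H-chromen-2-yl]-2-hydroxyphenyl]-4-hydroxyphenyl]-5,7-dihydroxy-4H-chromen-4-one
Conditions: H2 (1 atm), 10% Pd/C, THF/MeOH, rt
Reagents that add atoms: none
Why: Hydrogenolysis of the six aryl benzyl ethers is neutral, so no 4'-phenoxide is formed and retro-oxa-Michael racemisation of C2 is avoided, while the flavone C2''=C3'' bond (a vinylogous ester) and the C4 ketones should not be reduced at 1 atm.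

**Compound list**

1 | biphenyl-2,2'-diol (2,2'-biphenol) | Oc1ccccc1-c1ccccc1O | starting material
2 | 2,2'-bis(benzyloxy)biphenyl | C(Oc1ccccc1-c1ccccc1OCc1ccccc1)c1ccccc1 | intermediate
3 | 2,2'-bis(benzyloxy)-5,5'-dibromobiphenyl | Brc1ccc(OCc2ccccc2)c(c1)-c1cc(Br)ccc1OCc1ccccc1 | intermediate
4 | [4-(benzyloxy)-3-[2-(benzyloxy)-5-bromophenyl]phenyl]lithium | [Li]c1ccc(OCc2ccccc2)c(c1)-c1cc(Br)ccc1OCc1ccccc1 | intermediate (not isolated)
5 | lithium [4-(benzyloxy)-3-[2-(benzyloxy)-5-bromophenyl]phenyl]tri(propan-2-yloxy)borate | [Li+].CC(C)O[B-](OC(C)C)(OC(C)C)c1ccc(OCc2ccccc2)c(c1)-c1cc(Br)ccc1OCc1ccccc1 | intermediate (not isolated)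
6 | [4-(benzyloxy)-3-[2-(benzyloxy)-5-bromophenyl]phenyl]boronic acid | OB(O)c1ccc(OCc2ccccc2)c(c1)-c1cc(Br)ccc1OCc1ccccc1 | intermediate
7 | 1-(2,4,6-trihydroxyphenyl)ethanone (2',4',6'-trihydroxyacetophenone) | CC(=O)c1c(O)cc(O)cc1O | starting material
8 | 1-[2,4-bis(benzyloxy)-6-hydroxyphenyl]ethanone | CC(=O)c1c(O)cc(OCc2ccccc2)cc1OCc1ccccc1 | intermediate
9 | (E)-1-[2,4-bis(benzyloxy)-6-hydroxyphenyl]-3-(dimethylamino)prop-2-en-1-one | CN(C)/C=C/C(=O)c1c(O)cc(OCc2ccccc2)cc1OCc1ccccc1 | intermediate (not isolated)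
10 | 5,7-bis(benzyloxy)-4H-chromen-4-one | O=c1ccoc2cc(OCc3ccccc3)cc(OCc3ccccc3)c12 | intermediate
11 | 5,7-bis(benzyloxy)-2-[4-(benzyloxy)-3-[2-(benzyloxy)-5-bromophenyl]phenyl]-4H-chromen-4-one | O=c1cc(-c2ccc(OCc3ccccc3)c(-c3cc(Br)ccc3OCc3ccccc3)c2)oc2cc(OCc3ccccc3)cc(OCc3ccccc3)c12 | intermediate
12 | [4-(benzyloxy)-3-[2-(benzyloxy)-5-[5,7-bis(benzyloxy)-4-oxo-4H-chromen-2-yl]phenyl]phenyl]boronic acid | O=c1cc(-c2ccc(OCc3ccccc3)c(-c3cc(B(O)O)ccc3OCc3ccccc3)c2)oc2cc(OCc3ccccc3)cc(OCc3ccccc3)c12 | intermediate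
13 | (2S)-5,7-bis(benzyloxy)-2-[4-(benzyloxy)-3-[2-(benzyloxy)-5-[5,7-bis(benzyloxy)-4-oxo-4H-chromen-2-yl]phenyl]phenyl]-2,3-dihydro-4H-chromen-4-one | O=C1C[C@@H](c2ccc(OCc3ccccc3)c(-c3cc(-c4cc(=O)c5c(OCc6ccccc6)cc(OCc6ccccc6)cc5o4)ccc3OCc3ccccc3)c2)Oc2cc(OCc3ccccc3)cc(OCc3ccccc3)c21 | intermediate
14 | 2-[3-[5-[(2S)-5,7-dihydroxy-4-oxo-3,4-dihydro-2H-chromen-2-yl]-2-hydroxyphenyl]-4-hydroxyphenyl]-5,7-dihydroxy-4H-chromen-4-one | O=C1C[C@@H](c2ccc(O)c(-c3cc(-c4cc(=O)c5c(O)cc(O)cc5o4)ccc3O)c2)Oc2cc(O)cc(O)c21 | target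

**Totals**

Total step count: 9. Longest linear sequence: 7 (steps 1, 2, 3, 6, 7, 8, 9); steps 4 and 5 form the branch that supplies chromone 10 for steps 6 and 8.

**Steps most likely to fail**

Step 8. Carbometalation of the electron-rich, 5-alkoxy-flanked chromone may be slower than protodeboronation of the valuable boronic acid 12. The large meta-biaryl group may also erode facial discrimination, or β-aryloxide elimination from the rhodium enolate may open the ring and scramble C2.

The fallback gives up the aryl–C2 disconnection and closes the flavanone ring by oxa-Michael addition, with the enantiomer secured by kinetic resolution. It sets out from 11 and returns at 13: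
- Pd-catalysed reductive carbonylation of 11 (CO/H2, Pd(OAc)2, di(1-adamantyl)-n-butylphosphine, TMEDA, toluene, 100 °C) should give 4-(benzyloxy)-3-[2-(benzyloxy)-5-[5,7-bis(benzyloxy)-4-oxo-4H-chromen-2-yl]phenyl]benzaldehyde F1.
- Claisen–Schmidt condensation of this aldehyde with 8 (KOH, EtOH/THF, rt) should give (E)-1-[2,4-bis(benzyloxy)-6-hydroxyphenyl]-3-[4-(benzyloxy)-3-[2-(benzyloxy)-5-[5,7-bis(benzyloxy)-4-oxo-4H-chromen-2-yl]phenyl]phenyl]prop-2-en-1-one F2.
- NaOAc in refluxing EtOH should cyclise the chalcone to racemic 5,7-bis(benzyloxy)-2-[4-(benzyloxy)-3-[2-(benzyloxy)-5-[5,7-bis(benzyloxy)-4-oxo-4H-chromen-2-yl]phenyl]phenyl]-2,3-dihydro-4H-chromen-4-one F3.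
- Kinetic resolution by asymmetric transfer hydrogenation (Cp*Rh(III)/TsDPEN, HCO2H/Et3N, EtOAc, rt), with the catalyst enantiomer that reduces the (2R)-ketone faster, should convert the unwanted enantiomer into 2-[3-[5-[(2R,4R)-5,7-bis(benzyloxy)-4-hydroxy-3,4-dihydro-2H-chromen-2-yl]-2-(benzyloxy)phenyl]-4-(benzyloxy)phenyl]-5,7-bis(benzyloxy)-4H-chromen-4-one F4. The (2S)-ketone 13 is left behind and goes on to step 9; at most half of the material is carried forward.

Step 6. Oxidative homocoupling, protodeboronation or peroxide-mediated hydroxylation of the electron-rich boronic acid 6 may outrun carbopalladation of the electron-rich chromone. Palladium(0) may insert into the C–Br bond, or dehydrogenation may stop at the flavanone stage.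

The fallback builds the flavone ring by the classical chalcone route. It sets out from 3 and returns at 11:
- The monoaryllithium 4, made from 3 as in step 3, is quenched with DMF to give 4-(benzyloxy)-3-[2-(benzyloxy)-5-bromophenyl]benzaldehyde F5.
- Claisen–Schmidt condensation with 8 (KOH, EtOH, rt) should give (E)-1-[2,4-bis(benzyloxy)-6-hydroxyphenyl]-3-[4-(benzyloxy)-3-[2-(benzyloxy)-5-bromophenyl]phenyl]prop-2-en-1-one F6.
- Oxidative cyclisation with catalytic I2 in DMSO at 120 °C should give 11.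

Step 3. The exchange may not stop cleanly after one bromine: local excess of n-BuLi gives dilithiated material and leaves dibromide behind. Benzylic deprotonation may also compete.

The fallback replaces the statistical differentiation by one based on the large gap between the two pKa values of 2,2'-biphenol and on I/Br chemoselectivity. It sets out from 1 and returns at 6:
- Mono-O-benzylation of 1 (BnBr 1.0 equiv, K2CO3, acetone) should give 2'-(benzyloxy)biphenyl-2-ol F7.
- Iodination para to the free OH (NIS, cat. TsOH, MeCN) should give 2'-(benzyloxy)-5-iodobiphenyl-2-ol F8.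
- Benzylation (BnBr, K2CO3, DMF) should give 2,2'-bis(benzyloxy)-5-iodobiphenyl F9.
- NBS in MeCN should brominate the only ring that still has a free position para to oxygen, giving 2,2'-bis(benzyloxy)-5-bromo-5'-iodobiphenyl F10.
- Chemoselective iodine–magnesium exchange (iPrMgCl·LiCl, THF, −20 °C) should give [4-(benzyloxy)-3-[2-(benzyloxy)-5-bromophenyl]phenyl]magnesium chloride F11, which is borylated with B(OiPr)3 and hydrolysed with 1 M HCl to 6.

**Further compounds**

F1 | step 8 | 4-(benzyloxy)-3-[2-(benzyloxy)-5-[5,7-bis(benzyloxy)-4-oxo-4H-chromen-2-yl]phenyl]benzaldehyde | O=Cc1ccc(OCc2ccccc2)c(c1)-c1cc(ccc1OCc1ccccc1)-c1cc(=O)c2c(OCc3ccccc3)cc(OCc3ccccc3)cc2o1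
F2 | step 8 | (E)-1-[2,4-bis(benzyloxy)-6-hydroxyphenyl]-3-[4-(benzyloxy)-3-[2-(benzyloxy)-5-[5,7-bis(benzyloxy)-4-oxo-4H-chromen-2-yl]phenyl]phenyl]prop-2-en-1-one | O=C(/C=C/c1ccc(OCc2ccccc2)c(c1)-c1cc(ccc1OCc1ccccc1)-c1cc(=O)c2c(OCc3ccccc3)cc(OCc3ccccc3)cc2o1)c1c(O)cc(OCc2ccccc2)cc1OCc1ccccc1
F3 | step 8 | racemic 5,7-bis(benzyloxy)-2-[4-(benzyloxy)-3-[2-(benzyloxy)-5-[5,7-bis(benzyloxy)-4-oxo-4H-chromen-2-yl]phenyl]phenyl]-2,3-dihydro-4H-chromen-4-one | O=C1CC(c2ccc(OCc3ccccc3)c(-c3cc(-c4cc(=O)c5c(OCc6ccccc6)cc(OCc6ccccc6)cc5o4)ccc3OCc3ccccc3)c2)Oc2cc(OCc3ccccc3)cc(OCc3ccccc3)c21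
F4 | step 8 | 2-[3-[5-[(2R,4R)-5,7-bis(benzyloxy)-4-hydroxy-3,4-dihydro-2H-chromen-2-yl]-2-(benzyloxy)phenyl]-4-(benzyloxy)phenyl]-5,7-bis(benzyloxy)-4H-chromen-4-one | O[C@@H]1C[C@H](c2ccc(OCc3ccccc3)c(-c3cc(-c4cc(=O)c5c(OCc6ccccc6)cc(OCc6ccccc6)cc5o4)ccc3OCc3ccccc3)c2)Oc2cc(OCc3ccccc3)cc(OCc3ccccc3)c21
F5 | step 6 | 4-(benzyloxy)-3-[2-(benzyloxy)-5-bromophenyl]benzaldehyde | O=Cc1ccc(OCc2ccccc2)c(c1)-c1cc(Br)ccc1OCc1ccccc1
F6 | step 6 | (E)-1-[2,4-bis(benzyloxy)-6-hydroxyphenyl]-3-[4-(benzyloxy)-3-[2-(benzyloxy)-5-bromophenyl]phenyl]prop-2-en-1-one | O=C(/C=C/c1ccc(OCc2ccccc2)c(c1)-c1cc(Br)ccc1OCc1ccccc1)c1c(O)cc(OCc2ccccc2)cc1OCc1ccccc1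
F7 | step 3 | 2'-(benzyloxy)biphenyl-2-ol | Oc1ccccc1-c1ccccc1OCc1ccccc1
F8 | step 3 | 2'-(benzyloxy)-5-iodobiphenyl-2-ol | Oc1ccc(I)cc1-c1ccccc1OCc1ccccc1
F9 | step 3 | 2,2'-bis(benzyloxy)-5-iodobiphenyl | Ic1ccc(OCc2ccccc2)c(c1)-c1ccccc1OCc1ccccc1
F10 | step 3 | 2,2'-bis(benzyloxy)-5-bromo-5'-iodobiphenyl | Ic1ccc(OCc2ccccc2)c(c1)-c1cc(Br)ccc1OCc1ccccc1
F11 | step 3 | [4-(benzyloxy)-3-[2-(benzyloxy)-5-bromophenyl]phenyl]magnesium chloride | Cl[Mg]c1ccc(OCc2ccccc2)c(c1)-c1cc(Br)ccc1OCc1ccccc1
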